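Everything rests on opening ring B at C4'–C5'. Ring B is a cyclopent-2-enone, C1'–C2'(=O)–C3'=C4'–C5', whose alkene sits on the edge that carries no substituent; a silicon-directed Nazarov cyclisation exploits exactly this, since silicon on C4' decides where the alkene ends. In one operation the step closes ring B, forms C4'–C5', sets C5' by the sense of conrotation and C1' by protonation, and removes silicon. Its precursor is a cross-conjugated dienone on ring-A carbon C5: an (E)-ethylidene at C1', an (E)-2-(trimethylsilyl)vinyl group on the ketone, with the ring-A primary acetate, tertiary triethylsilyl ether and (E)-iodoalkene already in place.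

Key step: step 17

Remark on the chemistry: atom labels are those of the target (ring A C1 = carbinol carbon, C3 = carbon bearing the side chain, C5 = carbon bonded to ring B; ring B C1' to C5'); CIP descriptors follow the numbering of each name, and the change of label at the chain-bearing ring carbon between 10 and 11 reflects priorities only.

Step 1
Reactants: 1 (R)-limonene
Product: 3 (3R)-6-oxo-3-(prop-1-en-2-yl)heptanal, via ring-alkene ozonide 2 (not isolated)
Conditions: O3 (1.0 equiv), CH2Cl2, −78 °C; then Me2S, −78 °C → rt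
Reagents that add atoms: ozone, [O-][O+]=O
Why: Ozonolysis with reductive work-up; the trisubstituted ring alkene is more electron-rich than the 1,1-disubstituted isopropenyl group and should be cleaved first when ozone is limited, and the stereocentre is untouched.

Step 2
Reactants: 3 (3R)-6-oxo-3-(prop-1-en-2-yl)heptanal
Product: 4 1-[(4S)-4-(prop-1-en-2-yl)cyclopent-1-en-1-yl]ethan-1-one
Conditions: KOH (1% aq), Et2O, rt
Reagents that add atoms: none
Why: Intramolecular aldol condensation; hydroxide forms the ketone enolate at the methylene next to the ketone, which attacks the more electrophilic aldehyde in a five-membered closure and dehydrates to the conjugated enone, while the stereocentre is α to neither carbonyl and is kept.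

Step 3
Reactants: 4 1-[(4S)-4-(prop-1-en-2-yl)cyclopent-1-en-1-yl]ethan-1-one
Product: 5 (4S)-4-(prop-1-en-2-yl)cyclopent-1-ene-1-carboxylic acid
Conditions: NaOBr (pre-formed from Br2 and aq NaOH, 0 °C), 1,4-dioxane, 0 °C; then HCl (aq) to pH 2
Reagents that add atoms: sodium hydroxide, [Na+].[OH-]
Why: Haloform reaction of a conjugated methyl ketone; exhaustive α-bromination of the methyl group and cleavage by hydroxide removes that carbon as bromoform, and hypobromite ion in strong base does not add to the isolated alkene.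

Step 4
Reactants: 5 (4S)-4-(prop-1-en-2-yl)cyclopent-1-ene-1-carboxylic acid
Product: 6 [(4S)-4-(prop-1-en-2-yl)cyclopent-1-en-1-yl]methanol
Conditions: LiAlH4, Et2O, 0 °C → rt
Reagents that add atoms: none
Why: Hydride reduction of the carboxylic acid to the primary allylic alcohol, a 1,2-reduction that leaves the alkyl-substituted ring alkene intact.

Step 5
Reactants: 6 [(4S)-4-(prop-1-en-2-yl)cyclopent-1-en-1-yl]methanol
Product: 7 [(1S,3S,5S)-3-(prop-1-en-2-yl)-6-oxabicyclo[3.1.0]hexan-1-yl]methanol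
Conditions: Ti(OiPr)4 (10 mol%), L-(+)-diethyl tartrate (12 mol%), t-BuOOH (2 equiv), 4 Å MS, CH2Cl2, −20 °C
Reagents that add atoms: tert-butyl hydroperoxide, CC(C)(C)OO
Why: Sharpless asymmetric epoxidation; only the allylic-alcohol alkene is epoxidised, and L-(+)-tartrate should deliver oxygen to the face that gives the (1S,5S) epoxide, which is also the face anti to the C3 isopropenyl group (matched case), so the oxygen that becomes the tertiary hydroxyl is set trans to the C3 substituent.

Step 6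
Reactants: 7 [(1S,3S,5S)-3-(prop-1-en-2-yl)-6-oxabicyclo[3.1.0]hexan-1-yl]methanol; 8 allylmagnesium bromide
Product: 9 (1R,2R,4S)-1-(hydroxymethyl)-4-(prop-1-en-2-yl)-2-(prop-2-en-1-yl)cyclopentan-1-ol
Conditions: 8 (3 equiv), CuI (10 mol%), THF, −30 → 0 °C; NH4Cl (aq)
Reagents that add atoms: none
Why: Copper-catalysed SN2 opening of a 2,3-epoxy alcohol by an allyl Grignard reagent; the fully substituted epoxide carbon cannot be attacked, so the allyl group enters at ring-A C5 with inversion, trans to the new tertiary hydroxyl and therefore cis to the hydroxymethyl group and to the C3 isopropenyl group.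

Step 7
Reactants: 9 (1R,2R,4S)-1-(hydroxymethyl)-4-(prop-1-en-2-yl)-2-(prop-2-en-1-yl)cyclopentan-1-ol
Product: 10 triethyl{[(1R,2R,4S)-4-(prop-1-en-2-yl)-2-(prop-2-en-1-yl)-1-[(triethylsilyl)oxy]cyclopentyl]methoxy}silane
Conditions: TESOTf (2.5 equiv), 2,6-lutidine, CH2Cl2, −78 → 0 °C
Reagents that add atoms: triethylsilyl trifluoromethanesulfonate, CC[Si](CC)(CC)OS(=O)(=O)C(F)(F)F
Why: Silylation with a silyl triflate, reactive enough to cap the tertiary as well as the primary hydroxyl, so the tertiary silyl ether needed in the Nazarov precursor is installed here once and for all.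

Step 8
Reactants: 10 bis(triethylsilyl) ether of 9
Product: 11 methyl 2-[(1S,2R,4S)-4-acetyl-2-[(triethylsilyl)oxy]-2-{[(triethylsilyl)oxy]methyl}cyclopentyl]acetate
Conditions: O3, NaOH (2.5 M in MeOH), CH2Cl2, −78 °C; then AcOH, Me2S, −78 °C → rt
Reagents that add atoms: ozone, [O-][O+]=O; methanol, CO
Why: Ozonolysis in methanolic NaOH, which turns the terminal allyl alkene directly into the methyl ester and the 1,1-disubstituted isopropenyl alkene into the methyl ketone; acidification before warming protects the ring carbon next to the new ketone from epimerisation.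

Step 9
Reactants: 11 keto ester
Product: 12 methyl 2-[(1S,2R,4S)-4-[(E)-1-(4,4,5,5-tetramethyl-1,3,2-dioxaborolan-2-yl)prop-1-en-2-yl]-2-[(triethylsilyl)oxy]-2-{[(triethylsilyl)oxy]methyl}cyclopentyl]acetate
Conditions: CH2(Bpin)2 (1.3 equiv), lithium 2,2,6,6-tetramethylpiperidide (1.3 equiv), THF, 0 °C; then 11, −78 °C → rt
Reagents that add atoms: bis(pinacolato)borylmethane, CC1(C)OB(CB2OC(C)(C)C(C)(C)O2)OC1(C)C
Why: Boron-Wittig olefination; the lithiated geminal bis(boronate) adds to the ketone much faster than to the ester, and syn elimination of the boron–oxygen pair should place the remaining boryl group trans to the bulky ring substituent, giving the (E)-trisubstituted alkenyl boronate.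

Step 10
Reactants: 12 alkenyl boronate
Product: 13 methyl 2-[(1S,2R,4S)-4-[(E)-1-iodoprop-1-en-2-yl]-2-[(triethylsilyl)oxy]-2-{[(triethylsilyl)oxy]methyl}cyclopentyl]acetate
Conditions: NaOMe, MeOH/THF, 0 °C; then I2, 0 °C
Reagents that add atoms: iodine, II
Why: Iododeboronation of an alkenyl boronate through its borate complex (base first, then iodine), which replaces boron by iodine with retention of alkene geometry, and methoxide cannot harm a methyl ester.

Step 11
Reactants: 13 iodoalkene methyl ester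
Product: 14 2-[(1S,2R,4S)-4-[(E)-1-iodoprop-1-en-2-yl]-2-[(triethylsilyl)oxy]-2-{[(triethylsilyl)oxy]methyl}cyclopentyl]-N-methoxy-N-methylacetamide
Conditions: MeNHOMe·HCl (1.6 equiv), iPrMgCl (3.2 equiv), THF, −20 → 0 °C
Reagents that add atoms: N,O-dimethylhydroxylamine hydrochloride, CNOC.Cl
Why: Weinreb amide formation from an unhindered ester with the magnesium amide of N,O-dimethylhydroxylamine; the Grignard reagent is consumed by the ammonium salt as it is added, so the iodoalkene meets no free alkylmagnesium.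

Step 12
Reactants: 14 N-methoxy-N-methylamide; 15 (E)-(2-bromovinyl)trimethylsilane
Product: 17 (3E)-1-[(1S,2R,4S)-4-[(E)-1-iodoprop-1-en-2-yl]-2-[(triethylsilyl)oxy]-2-{[(triethylsilyl)oxy]methyl}cyclopentyl]-4-(trimethylsilyl)but-3-en-2-one, via (E)-2-(trimethylsilyl)vinylmagnesium bromide 16 (not isolated)
Conditions: 15, Mg, THF, 40 °C; then 14, THF, 0 °C; NH4Cl (aq)
Reagents that add atoms: none
Why: Weinreb ketone synthesis; the alkenyl Grignard reagent adds only once because the magnesium chelate of the tetrahedral adduct survives until work-up, and the (E)-geometry of the silylvinyl unit is carried through.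

Step 13
Reactants: 17 β-silyl enone; 18 acetaldehyde
Product: 20 (1E)-5-hydroxy-4-[(1S,2R,4S)-4-[(E)-1-iodoprop-1-en-2-yl]-2-[(triethylsilyl)oxy]-2-{[(triethylsilyl)oxy]methyl}cyclopentyl]-1-(trimethylsilyl)hex-1-en-3-one (both new centres as a mixture), via lithium enolate 19 (not isolated)
Conditions: LiN(iPr)2 (1.1 equiv), THF, −78 °C; then 18, −78 °C; NH4Cl (aq)
Reagents that add atoms: none
Why: Directed aldol addition; the ketone carries α-hydrogens only on the methylene next to ring A, so one regioisomeric enolate forms, and the two new stereocentres need no control because both are removed in the next step.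

Step 14
Reactants: 20 aldol adduct
Product: 22 (1E,4E)-4-[(1S,2R,4S)-4-[(E)-1-iodoprop-1-en-2-yl]-2-[(triethylsilyl)oxy]-2-{[(triethylsilyl)oxy]methyl}cyclopentyl]-1-(trimethylsilyl)hexa-1,4-dien-3-one, via β-mesyloxy ketone 21 (not isolated)
Conditions: MsCl, Et3N, CH2Cl2, 0 °C; then DBU, 0 °C → rt
Reagents that add atoms: none
Why: Mesylation followed by E1cB elimination, which should favour the conjugated (E)-ethylidene ketone with the methyl group anti to the carbonyl.

Step 15
Reactants: 22 bis(silyl ether) dienone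
Product: 23 (1E,4E)-4-[(1S,2R,4S)-2-(hydroxymethyl)-4-[(E)-1-iodoprop-1-en-2-yl]-2-[(triethylsilyl)oxy]cyclopentyl]-1-(trimethylsilyl)hexa-1,4-dien-3-one
Conditions: PPTS (cat.), MeOH/CH2Cl2, 0 °C
Reagents that add atoms: none
Why: Acid-catalysed methanolysis of a silyl ether, in which the unhindered primary triethylsilyl ether is cleaved far faster than the hindered tertiary one.

Step 16
Reactants: 23 primary alcohol
Product: 24 [(1R,2S,4S)-4-[(E)-1-iodoprop-1-en-2-yl]-2-[(2E,5E)-4-oxo-6-(trimethylsilyl)hexa-2,5-dien-3-yl]-1-[(triethylsilyl)oxy]cyclopentyl]methyl acetate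
Conditions: Ac2O, pyridine, DMAP (cat.), CH2Cl2, 0 °C → rt
Reagents that add atoms: acetic anhydride, CC(=O)OC(C)=O
Why: Acetylation of the primary alcohol by nucleophilic catalysis, which completes the Nazarov precursor with the acetate of the target already in place.

Step 17
Reactants: 24 Nazarov precursor
Product: 26 [(1R,2S,4S)-4-[(E)-1-iodoprop-1-en-2-yl]-2-[(1S,5R)-5-methyl-2-oxocyclopent-3-en-1-yl]-1-[(triethylsilyl)oxy]cyclopentyl]methyl acetate, via iron dienolate 25 (not isolated)
Conditions: FeCl3 (1.1 equiv), CH2Cl2, −50 → −20 °C; then transfer into cold pH 7 phosphate buffer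
Reagents that add atoms: none
Why: FeCl3 binds the ketone oxygen and turns the cross-conjugated dienone into a 3-oxidopentadienyl cation, whose thermal conrotatory 4π electrocyclisation joins C4' to C5'; the β-silicon on C4' stabilises the oxyallyl cation at C3' and is lost as Me3SiCl, which fixes the alkene at C3'=C4' and leaves iron dienolate 25, protonated at C1' in the quench. The closest known reaction type is the silicon-directed Nazarov cyclisation of β-silyl divinyl ketones promoted by FeCl3. Ring B closes by cationic 4π electrocyclisation of the s-trans,s-trans conformer, a geometry that the α-substituent (ring A) favours. C5' is set by torquoselectivity under control of C5: the (E)-methyl is outside and cis to ring A, and of the two conrotations only the one leading to (5'R) lets ring A settle with C5–H facing the iron-bound oxygen while the methyl lies beside C4H2 and not beside the fully substituted C1, so the developing ring should prefer that sense; this 1,3-induction across the planar C1' is the least secure element. C1' is set by kinetic protonation of 25 on the face away from the adjacent C5' methyl, which places ring A cis to the methyl, and the cold neutral quench with no base afterwards preserves this less stable cis pair. The step also needs chemoselectivity, which the substrate secures through the silyl ether on the tertiary oxygen (no capture of the cation by a free hydroxyl), the inert primary acetate and the electron-poor iodoalkene.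

Step 18
Reactants: 26 Nazarov product
Product: 27 [(1R,2S,4S)-1-hydroxy-4-[(E)-1-iodoprop-1-en-2-yl]-2-[(1S,5R)-5-methyl-2-oxocyclopent-3-en-1-yl]cyclopentyl]methyl acetate
Conditions: HF·pyridine, pyridine, THF, 0 °C → rt
Reagents that add atoms: none
Why: Fluoride-driven cleavage of the tertiary silyl ether under buffered conditions that leave the acetate, the iodoalkene and the epimerisable centre next to the ketone untouched.

Step 19
Reactants: 28 2-methylbut-3-yn-2-ol
Product: 29 (E)-2-methyl-4-(tributylstannyl)but-3-en-2-ol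
Conditions: Bu3SnH, PdCl2(PPh3)2 (2 mol%), THF, rt
Reagents that add atoms: tributyltin hydride, CCCC[SnH](CCCC)CCCC
Why: Palladium-catalysed hydrostannation of a terminal alkyne; syn addition gives the (E)-alkene and the bulky tertiary carbinol directs tin to the terminal carbon.

Step 20
Reactants: 27 iodoalkene with free tertiary hydroxyl; 29 (E)-2-methyl-4-(tributylstannyl)but-3-en-2-ol
Product: 30 [(1R,2S,4S)-1-hydroxy-4-[(2E,4E)-6-hydroxy-6-methylhepta-2,4-dien-2-yl]-2-[(1S,5R)-5-methyl-2-oxocyclopent-3-en-1-yl]cyclopentyl]methyl acetate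
Conditions: PdCl2(MeCN)2 (5 mol%), DMF, rt, dark
Reagents that add atoms: none
Why: Stille coupling of an alkenyl iodide with an alkenylstannane under neutral, ligand-free conditions; both alkene geometries are retained, giving the (2E,4E)-diene, and no base is present to epimerise C1'.

Step 21
Reactants: 30 dienyl tertiary alcohol
Product: 31 [(1R,2S,4S)-1-hydroxy-4-[(2E,4E)-6-hydroperoxy-6-methylhepta-2,4-dien-2-yl]-2-[(1S,5R)-5-methyl-2-oxocyclopent-3-en-1-yl]cyclopentyl]methyl acetate
Conditions: H2O2 (50% aq, large excess), TsOH·H2O (cat.), THF, 0 °C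
Reagents that add atoms: hydrogen peroxide, OO
Why: Acid-catalysed SN1 perhydrolysis of a tertiary allylic alcohol; only the dienyl carbinol ionises under mild acid (the ring tertiary alcohol does not), and excess hydrogen peroxide should capture the pentadienyl cation at its less hindered dimethyl-substituted terminus, which restores the conjugated (2E,4E)-diene.

Compound list
1 | (R)-limonene, (4R)-1-methyl-4-(prop-1-en-2-yl)cyclohex-1-ene | CC1=CC[C@@H](CC1)C(C)=C | starting material
2 | ring-alkene ozonide, 1-methyl-4-(prop-1-en-2-yl)-7,8,9-trioxabicyclo[4.2.1]nonane (isopropenyl-bearing carbon as in 1) | CC12CC[C@@H](C(C)=C)CC(O1)OO2 | intermediate (not isolated)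
3 | (3R)-6-oxo-3-(prop-1-en-2-yl)heptanal | O=CC[C@@H](CCC(C)=O)C(C)=C | intermediate
4 | 1-[(4S)-4-(prop-1-en-2-yl)cyclopent-1-en-1-yl]ethan-1-one | CC(=O)C1=CC[C@@H](C1)C(C)=C | intermediate
5 | (4S)-4-(prop-1-en-2-yl)cyclopent-1-ene-1-carboxylic acid | OC(=O)C1=CC[C@@H](C1)C(C)=C | intermediate
6 | [(4S)-4-(prop-1-en-2-yl)cyclopent-1-en-1-yl]methanol | OCC1=CC[C@@H](C1)C(C)=C | intermediate
7 | [(1S,3S,5S)-3-(prop-1-en-2-yl)-6-oxabicyclo[3.1.0]hexan-1-yl]methanol | OC[C@@]12C[C@@H](C(C)=C)C[C@@H]1O2 | intermediate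
8 | allylmagnesium bromide | C=CC[Mg]Br | starting material
9 | (1R,2R,4S)-1-(hydroxymethyl)-4-(prop-1-en-2-yl)-2-(prop-2-en-1-yl)cyclopentan-1-ol | OC[C@@]1(O)C[C@@H](C(C)=C)C[C@H]1CC=C | intermediate
10 | triethyl{[(1R,2R,4S)-4-(prop-1-en-2-yl)-2-(prop-2-en-1-yl)-1-[(triethylsilyl)oxy]cyclopentyl]methoxy}silane | CC[Si](CC)(CC)OC[C@@]1(O[Si](CC)(CC)CC)C[C@@H](C(C)=C)C[C@H]1CC=C | intermediate
11 | methyl 2-[(1S,2R,4S)-4-acetyl-2-[(triethylsilyl)oxy]-2-{[(triethylsilyl)oxy]methyl}cyclopentyl]acetate | CC[Si](CC)(CC)OC[C@@]1(O[Si](CC)(CC)CC)C[C@@H](C(C)=O)C[C@H]1CC(=O)OC | intermediate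
12 | methyl 2-[(1S,2R,4S)-4-[(E)-1-(4,4,5,5-tetramethyl-1,3,2-dioxaborolan-2-yl)prop-1-en-2-yl]-2-[(triethylsilyl)oxy]-2-{[(triethylsilyl)oxy]methyl}cyclopentyl]acetate | CC[Si](CC)(CC)OC[C@@]1(O[Si](CC)(CC)CC)C[C@@H](/C(C)=C/B2OC(C)(C)C(C)(C)O2)C[C@H]1CC(=O)OC | intermediate
13 | methyl 2-[(1S,2R,4S)-4-[(E)-1-iodoprop-1-en-2-yl]-2-[(triethylsilyl)oxy]-2-{[(triethylsilyl)oxy]methyl}cyclopentyl]acetate | CC[Si](CC)(CC)OC[C@@]1(O[Si](CC)(CC)CC)C[C@@H](/C(C)=C/I)C[C@H]1CC(=O)OC | intermediate
14 | 2-[(1S,2R,4S)-4-[(E)-1-iodoprop-1-en-2-yl]-2-[(triethylsilyl)oxy]-2-{[(triethylsilyl)oxy]methyl}cyclopentyl]-N-methoxy-N-methylacetamide | CC[Si](CC)(CC)OC[C@@]1(O[Si](CC)(CC)CC)C[C@@H](/C(C)=C/I)C[C@H]1CC(=O)N(C)OC | intermediate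
15 | (E)-(2-bromovinyl)trimethylsilane | C[Si](C)(C)/C=C/Br | starting material
16 | (E)-2-(trimethylsilyl)vinylmagnesium bromide | C[Si](C)(C)/C=C/[Mg]Br | intermediate (not isolated)
17 | (3E)-1-[(1S,2R,4S)-4-[(E)-1-iodoprop-1-en-2-yl]-2-[(triethylsilyl)oxy]-2-{[(triethylsilyl)oxy]methyl}cyclopentyl]-4-(trimethylsilyl)but-3-en-2-one | CC[Si](CC)(CC)OC[C@@]1(O[Si](CC)(CC)CC)C[C@@H](/C(C)=C/I)C[C@H]1CC(=O)/C=C/[Si](C)(C)C | intermediate
18 | acetaldehyde | CC=O | starting material
19 | lithium enolate of 17 (deprotonated at the methylene next to ring A) | CC[Si](CC)(CC)OC[C@@]1(O[Si](CC)(CC)CC)C[C@@H](/C(C)=C/I)C[C@H]1C=C(O[Li])/C=C/[Si](C)(C)C | intermediate (not isolated)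
20 | (1E)-5-hydroxy-4-[(1S,2R,4S)-4-[(E)-1-iodoprop-1-en-2-yl]-2-[(triethylsilyl)oxy]-2-{[(triethylsilyl)oxy]methyl}cyclopentyl]-1-(trimethylsilyl)hex-1-en-3-one (mixture at C4 and C5 of the chain) | CC[Si](CC)(CC)OC[C@@]1(O[Si](CC)(CC)CC)C[C@@H](/C(C)=C/I)C[C@H]1C(C(C)O)C(=O)/C=C/[Si](C)(C)C | intermediate
21 | methanesulfonate of 20 (β-mesyloxy ketone) | CC[Si](CC)(CC)OC[C@@]1(O[Si](CC)(CC)CC)C[C@@H](/C(C)=C/I)C[C@H]1C(C(C)OS(C)(=O)=O)C(=O)/C=C/[Si](C)(C)C | intermediate (not isolated)
22 | (1E,4E)-4-[(1S,2R,4S)-4-[(E)-1-iodoprop-1-en-2-yl]-2-[(triethylsilyl)oxy]-2-{[(triethylsilyl)oxy]methyl}cyclopentyl]-1-(trimethylsilyl)hexa-1,4-dien-3-one | CC[Si](CC)(CC)OC[C@@]1(O[Si](CC)(CC)CC)C[C@@H](/C(C)=C/I)C[C@H]1/C(=C\C)C(=O)/C=C/[Si](C)(C)C | intermediate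
23 | (1E,4E)-4-[(1S,2R,4S)-2-(hydroxymethyl)-4-[(E)-1-iodoprop-1-en-2-yl]-2-[(triethylsilyl)oxy]cyclopentyl]-1-(trimethylsilyl)hexa-1,4-dien-3-one | OC[C@@]1(O[Si](CC)(CC)CC)C[C@@H](/C(C)=C/I)C[C@H]1/C(=C\C)C(=O)/C=C/[Si](C)(C)C | intermediate
24 | [(1R,2S,4S)-4-[(E)-1-iodoprop-1-en-2-yl]-2-[(2E,5E)-4-oxo-6-(trimethylsilyl)hexa-2,5-dien-3-yl]-1-[(triethylsilyl)oxy]cyclopentyl]methyl acetate (Nazarov precursor) | CC(=O)OC[C@@]1(O[Si](CC)(CC)CC)C[C@@H](/C(C)=C/I)C[C@H]1/C(=C\C)C(=O)/C=C/[Si](C)(C)C | intermediate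
25 | dichloroiron dienolate of 26: ring A as in 24, bonded at C5 to C1 of a (5R)-5-methyl-2-oxidocyclopenta-1,3-diene | CC(=O)OC[C@@]1(O[Si](CC)(CC)CC)C[C@@H](/C(C)=C/I)C[C@H]1C1=C(O[Fe](Cl)Cl)C=C[C@H]1C | intermediate (not isolated)
26 | [(1R,2S,4S)-4-[(E)-1-iodoprop-1-en-2-yl]-2-[(1S,5R)-5-methyl-2-oxocyclopent-3-en-1-yl]-1-[(triethylsilyl)oxy]cyclopentyl]methyl acetate | CC(=O)OC[C@@]1(O[Si](CC)(CC)CC)C[C@@H](/C(C)=C/I)C[C@H]1[C@H]1C(=O)C=C[C@H]1C | intermediate
27 | [(1R,2S,4S)-1-hydroxy-4-[(E)-1-iodoprop-1-en-2-yl]-2-[(1S,5R)-5-methyl-2-oxocyclopent-3-en-1-yl]cyclopentyl]methyl acetate | CC(=O)OC[C@@]1(O)C[C@@H](/C(C)=C/I)C[C@H]1[C@H]1C(=O)C=C[C@H]1C | intermediate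
28 | 2-methylbut-3-yn-2-ol | CC(C)(O)C#C | starting material
29 | (E)-2-methyl-4-(tributylstannyl)but-3-en-2-ol | CC(C)(O)/C=C/[Sn](CCCC)(CCCC)CCCC | intermediate
30 | [(1R,2S,4S)-1-hydroxy-4-[(2E,4E)-6-hydroxy-6-methylhepta-2,4-dien-2-yl]-2-[(1S,5R)-5-methyl-2-oxocyclopent-3-en-1-yl]cyclopentyl]methyl acetate | CC(=O)OC[C@@]1(O)C[C@@H](/C(C)=C/C=C/C(C)(C)O)C[C@H]1[C@H]1C(=O)C=C[C@H]1C | intermediate
31 | [(1R,2S,4S)-1-hydroxy-4-[(2E,4E)-6-hydroperoxy-6-methylhepta-2,4-dien-2-yl]-2-[(1S,5R)-5-methyl-2-oxocyclopent-3-en-1-yl]cyclopentyl]methyl acetate | CC(=O)OC[C@@]1(O)C[C@@H](/C(C)=C/C=C/C(C)(C)OO)C[C@H]1[C@H]1C(=O)C=C[C@H]1C | target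

Total step count: 21.
Longest linear sequence: 20 steps (steps 1 to 18, then 20 and 21; step 19 prepares the stannane).

Steps most likely to fail

1. Step 17. The conrotation may run in the opposite sense or with little preference, because the only bias is 1,3-induction from C5 across a planar carbon. The proton may also be delivered syn to the methyl, or the α-centre may equilibrate to the trans arrangement during work-up or chromatography. The fallback builds ring B by sigmatropic rearrangement and metathesis; it sets out from 13 and rejoins the route at 26. The methyl ester of 13 is cleaved with Me3SnOH (1,2-dichloroethane, 80 °C) to the carboxylic acid F1, which is esterified with (E)-but-2-en-1-ol (DCC, DMAP) to the (E)-crotyl ester F2. Ireland–Claisen rearrangement (LiN(iPr)2, THF, −78 °C; Me3SiCl; warming to rt) through the chair transition state of the kinetic silyl ketene acetal should give the 2,3-anti pent-4-enoic acid F3. Here C1' is set by 1,2-induction: allylic strain turns C5–H toward the ester oxygen, so the new bond forms on the face away from ring-A C1, and the chair then fixes C5'. The acid is converted into the N-methoxy-N-methylamide F4 (carbonyldiimidazole, MeNHOMe·HCl), and vinylmagnesium bromide gives the vinyl ketone F5. Ring-closing metathesis with the second-generation Grubbs catalyst (CH2Cl2, 40 °C) forms C3'=C4' and gives the bis(silyl ether) cyclopentenone F6. Methanolysis of the primary silyl ether (PPTS, MeOH) gives the primary alcohol F7, and acetylation (Ac2O, pyridine) gives 26.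

2. Step 21. After ionisation the hydroperoxide may enter at the other tertiary terminus of the pentadienyl cation (allylic transposition), the cation may lose a proton to a triene, or the acid may epimerise the centre next to the ketone. The fallback brings the peroxide in on the coupling partner; it sets out from 27 and ends at 31. Commercial 2-methylbut-3-en-2-ol is converted with H2O2 and catalytic H2SO4 (0 °C) into 2-hydroperoxy-2-methylbut-3-ene F8 and protected with 2-methoxypropene (PPTS) as the peroxyketal F9. Heck coupling of 27 with F9 (Pd(OAc)2, Ag2CO3, DMF, rt) joins the iodoalkene carbon to the terminal alkene carbon; β-hydride elimination is possible only toward the new bond, so the (2E,4E)-diene peroxyketal F10 should result, dialkyl peroxides being tolerated in palladium-mediated couplings. Aqueous acetic acid in THF then removes the ketal and gives 31.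

3. Step 9. The boron-stabilised carbanion may enolise the methyl ketone and not add to it, which would epimerise the ring carbon next to the ketone, and the elimination may not be fully (E)-selective. The fallback makes the iodoalkene by alkyne carbometalation; it sets out from 11 and rejoins the route at 13. Kinetic deprotonation on the methyl side (KN(SiMe3)2, THF, −78 °C) and trapping with PhNTf2 gives the enol triflate F11. Elimination with excess LiN(iPr)2 at −78 °C, the ester riding through as its enolate, gives the terminal alkyne F12. Negishi carboalumination (AlMe3, Cp2ZrCl2, one equivalent of water, CH2Cl2, −20 °C) followed by I2 gives 13, the (E)-geometry being fixed by syn addition.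

Further compounds
F1 | step 17 | 2-[(1S,2R,4S)-4-[(E)-1-iodoprop-1-en-2-yl]-2-[(triethylsilyl)oxy]-2-{[(triethylsilyl)oxy]methyl}cyclopentyl]acetic acid | CC[Si](CC)(CC)OC[C@@]1(O[Si](CC)(CC)CC)C[C@@H](/C(C)=C/I)C[C@H]1CC(=O)O
F2 | step 17 | (E)-but-2-en-1-yl 2-[(1S,2R,4S)-4-[(E)-1-iodoprop-1-en-2-yl]-2-[(triethylsilyl)oxy]-2-{[(triethylsilyl)oxy]methyl}cyclopentyl]acetate | CC[Si](CC)(CC)OC[C@@]1(O[Si](CC)(CC)CC)C[C@@H](/C(C)=C/I)C[C@H]1CC(=O)OC/C=C/C
F3 | step 17 | (2S,3R)-2-[(1S,2R,4S)-4-[(E)-1-iodoprop-1-en-2-yl]-2-[(triethylsilyl)oxy]-2-{[(triethylsilyl)oxy]methyl}cyclopentyl]-3-methylpent-4-enoic acid | CC[Si](CC)(CC)OC[C@@]1(O[Si](CC)(CC)CC)C[C@@H](/C(C)=C/I)C[C@H]1[C@@H](C(=O)O)[C@H](C)C=C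
F4 | step 17 | (2S,3R)-2-[(1S,2R,4S)-4-[(E)-1-iodoprop-1-en-2-yl]-2-[(triethylsilyl)oxy]-2-{[(triethylsilyl)oxy]methyl}cyclopentyl]-N-methoxy-N,3-dimethylpent-4-enamide | CC[Si](CC)(CC)OC[C@@]1(O[Si](CC)(CC)CC)C[C@@H](/C(C)=C/I)C[C@H]1[C@@H](C(=O)N(C)OC)[C@H](C)C=C
F5 | step 17 | (4S,5R)-4-[(1S,2R,4S)-4-[(E)-1-iodoprop-1-en-2-yl]-2-[(triethylsilyl)oxy]-2-{[(triethylsilyl)oxy]methyl}cyclopentyl]-5-methylhepta-1,6-dien-3-one | CC[Si](CC)(CC)OC[C@@]1(O[Si](CC)(CC)CC)C[C@@H](/C(C)=C/I)C[C@H]1[C@@H](C(=O)C=C)[C@H](C)C=C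
F6 | step 17 | (4R,5S)-5-[(1S,2R,4S)-4-[(E)-1-iodoprop-1-en-2-yl]-2-[(triethylsilyl)oxy]-2-{[(triethylsilyl)oxy]methyl}cyclopentyl]-4-methylcyclopent-2-en-1-one | CC[Si](CC)(CC)OC[C@@]1(O[Si](CC)(CC)CC)C[C@@H](/C(C)=C/I)C[C@H]1[C@H]1C(=O)C=C[C@H]1C
F7 | step 17 | (4R,5S)-5-[(1S,2R,4S)-2-(hydroxymethyl)-4-[(E)-1-iodoprop-1-en-2-yl]-2-[(triethylsilyl)oxy]cyclopentyl]-4-methylcyclopent-2-en-1-one | OC[C@@]1(O[Si](CC)(CC)CC)C[C@@H](/C(C)=C/I)C[C@H]1[C@H]1C(=O)C=C[C@H]1C
F8 | step 21 | 2-hydroperoxy-2-methylbut-3-ene | CC(C)(OO)C=C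
F9 | step 21 | 2-[(2-methoxypropan-2-yl)peroxy]-2-methylbut-3-ene | COC(C)(C)OOC(C)(C)C=C
F10 | step 21 | [(1R,2S,4S)-1-hydroxy-4-[(2E,4E)-6-[(2-methoxypropan-2-yl)peroxy]-6-methylhepta-2,4-dien-2-yl]-2-[(1S,5R)-5-methyl-2-oxocyclopent-3-en-1-yl]cyclopentyl]methyl acetate | CC(=O)OC[C@@]1(O)C[C@@H](/C(C)=C/C=C/C(C)(C)OOC(C)(C)OC)C[C@H]1[C@H]1C(=O)C=C[C@H]1C
F11 | step 9 | methyl 2-[(1S,2R,4S)-2-[(triethylsilyl)oxy]-2-{[(triethylsilyl)oxy]methyl}-4-{1-[(trifluoromethanesulfonyl)oxy]ethenyl}cyclopentyl]acetate | CC[Si](CC)(CC)OC[C@@]1(O[Si](CC)(CC)CC)C[C@@H](C(=C)OS(=O)(=O)C(F)(F)F)C[C@H]1CC(=O)OC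
F12 | step 9 | methyl 2-[(1S,2R,4S)-4-ethynyl-2-[(triethylsilyl)oxy]-2-{[(triethylsilyl)oxy]methyl}cyclopentyl]acetate | CC[Si](CC)(CC)OC[C@@]1(O[Si](CC)(CC)CC)C[C@@H](C#C)C[C@H]1CC(=O)OC
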